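**Retrosynthetic overview**

1. Megaphone ⇒ loss of methanol (E1cB) from a 4,5-dimethoxycyclohexanone; the C4 methoxy stereocentre comes unchanged from the chiral pool.
2. That cyclohexanone ⇒ a 1-[(Z)-alkenyl]-trans-3,4-dimethoxycyclopentanol + 3,4,5-trimethoxybenzaldehyde, joined by a catalytic asymmetric Prins addition/semipinacol ring expansion that makes C7–C8, the quaternary C6 and the six-membered ring and sets C6, C7 and C8.
3. The alkenyl cyclopentanol ⇒ ethynyl Grignard addition to C2-symmetric (3R,4R)-3,4-dimethoxycyclopentanone, then anti-allylmagnesiation/methylation; the ketone ⇒ (R)-4-hydroxycyclopent-2-enone by O-methylation and trans oxa-Michael addition of methanol.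
4. The aldehyde ⇒ p-cresol by bromination/side-chain oxidation, copper-mediated methoxylation and O-methylation.
5. Ring order: the arene and the cyclopentane are bought; the cyclohexenone ring is formed last, by expansion of the cyclopentane.

Assumption: C1–C6 are the ring carbons of megaphone (C1 carbonyl, C6 quaternary), C7 the carbinol carbon and C8 the methyl-bearing carbon; the (S,S)-catalyst of step 7 is taken to give the (6R,7R,8S) sense, and if the induction is opposite its (R,R)-enantiomer is used.

**Step 1**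
Reactants: 1 (R)-4-hydroxycyclopent-2-en-1-one
Product: 2 (R)-4-methoxycyclopent-2-en-1-one
Conditions: MeI, Ag2O, MeCN, 23 °C, dark
Reagents that add atoms: iodomethane, CI
Why: Neutral Ag2O-promoted O-methylation (Purdie/Williamson type) avoids base-induced elimination or racemisation of the 4-oxygenated enone, so C4 is carried through unchanged.

**Step 2**
Reactants: 2 (R)-4-methoxycyclopent-2-en-1-one
Product: 3 (3R,4R)-3,4-dimethoxycyclopentan-1-one
Conditions: NaOMe (5 mol %), MeOH, −20 → 0 °C; AcOH quench
Reagents that add atoms: methanol, CO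
Why: Base-catalysed oxa-Michael addition of methanol occurs anti to the C4 methoxy group and gives the trans, C2-symmetric adduct, and reversal of the trans adduct returns only the same enantiomer of the enone.

**Step 3**
Reactants: 3 (3R,4R)-3,4-dimethoxycyclopentan-1-one; 4 ethynylmagnesium bromide
Product: 5 (3R,4R)-1-ethynyl-3,4-dimethoxycyclopentan-1-ol
Conditions: LaCl3·2LiCl (1 equiv), THF, −20 °C; aq NH4Cl
Reagents that add atoms: none
Why: Lanthanum-promoted 1,2-addition of an alkynyl Grignard reagent outruns enolisation and loss of methoxide, and because the ketone is C2-symmetric its faces are equivalent and the carbinol carbon is not a stereocentre.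

**Step 4**
Reactants: 5 (3R,4R)-1-ethynyl-3,4-dimethoxycyclopentan-1-ol; 6 allylmagnesium chloride
Product: 8 (3R,4R)-1-[(2Z)-hexa-2,5-dien-3-yl]-3,4-dimethoxycyclopentan-1-ol, via alkenylmagnesium chelate 7 (not isolated)
Conditions: 6 (3 equiv), THF, 0 → 50 °C; then CuI (10 mol %), MeI, −20 → 23 °C; aq NH4Cl
Reagents that add atoms: iodomethane, CI
Why: Hydroxyl-directed anti-carbomagnesiation of the propargylic alkoxide puts allyl on the proximal carbon and magnesium on the distal carbon cis to oxygen, and copper-catalysed alkylation with retention then places the methyl cis to the carbinol, giving the (Z)-alkene.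

**Step 5**
Reactants: 9 4-methylphenol (p-cresol)
Product: 12 3,5-dibromo-4-hydroxybenzaldehyde, via 2,6-dibromo-4-methylphenol 10 (not isolated), via 2,6-dibromo-4-(dibromomethyl)phenol 11 (not isolated)
Conditions: Br2 (2 equiv), o-dichlorobenzene, 35 °C; Br2 (2 equiv), 160 °C; then H2O, 100 °C
Reagents that add atoms: bromine, BrBr; water, O
Why: Electrophilic aromatic bromination ortho to the hydroxyl, then high-temperature benzylic dibromination and hydrolysis of the benzal bromide, is the established one-pot route from p-cresol; no stereocentre is involved.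

**Step 6**
Reactants: 12 3,5-dibromo-4-hydroxybenzaldehyde
Product: 14 3,4,5-trimethoxybenzaldehyde, via syringaldehyde 13 (not isolated)
Conditions: NaOMe (4 equiv), CuCl (10 mol %), DMF–MeOH, 115 °C; then Me2SO4 (2.5 equiv), 60 °C
Reagents that add atoms: sodium methoxide, [Na+].[O-]C; dimethyl sulfate, COS(=O)(=O)OC
Why: Copper-catalysed Ullmann-type methoxylation of both aryl bromides is followed by Williamson O-methylation of the phenoxide in the same pot; no stereocentre is involved.

**Step 7**
Reactants: 8 (3R,4R)-1-[(2Z)-hexa-2,5-dien-3-yl]-3,4-dimethoxycyclopentan-1-ol; 14 3,4,5-trimethoxybenzaldehyde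
Product: 16 megaphone [(4R,6R)-6-[(1R,2S)-1-hydroxy-1-(3,4,5-trimethoxyphenyl)propan-2-yl]-4-methoxy-6-(prop-2-en-1-yl)cyclohex-2-en-1-one], via ring-expanded hydroxy ketone 15 (not isolated)
Conditions: (S,S)-IDPi (imidodiphosphorimidate from (S)-3,3'-bis[3,5-bis(trifluoromethyl)phenyl]-BINOL, N-triflyl; 5 mol %), PhMe, −40 °C; then DBU (1.5 equiv), 40 °C
Reagents that add atoms: none
Why: Proposed new method: the confined chiral Brønsted acid activates the aldehyde inside its pocket, the distal alkene carbon C8 attacks one aldehyde face through an open antiperiplanar transition state (aryl gauche to the C8 hydrogen, giving the 7,8-syn relationship), and the charge building at C6 is quenched in the same event by antiperiplanar 1,2-shift of a ring CH2 from the carbinol carbon, the hydroxyl becoming the ketone and returning the proton; anti addition across the (Z)-alkene fixes C6 relative to C8, the catalyst fixes the absolute sense at C6, C7 and C8, and because the two ring CH2 groups are equivalent through the C2 symmetry either migration gives the same ketone 15, which on adding DBU loses its β-methoxy group by E1cB (only C2 is enolisable) to give the enone; the closest known reaction types are halonium- and proton-induced semipinacol ring expansions of 1-alkenylcycloalkanols and the imidodiphosphorimidate-catalysed asymmetric Prins reaction, but an intermolecular, aldehyde-initiated, catalyst-controlled Prins addition/semipinacol ring expansion of an unactivated alkenyl cyclopentanol has not been shown.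

**Compound list**

1 | (R)-4-hydroxycyclopent-2-en-1-one | O=C1C=C[C@H](O)C1 | starting material
2 | (R)-4-methoxycyclopent-2-en-1-one | O=C1C=C[C@H](OC)C1 | intermediate
3 | (3R,4R)-3,4-dimethoxycyclopentan-1-one | O=C1C[C@@H](OC)[C@H](OC)C1 | intermediate
4 | ethynylmagnesium bromide | C#C[Mg]Br | starting material
5 | (3R,4R)-1-ethynyl-3,4-dimethoxycyclopentan-1-ol | C#CC1(O)C[C@@H](OC)[C@H](OC)C1 | intermediate
6 | allylmagnesium chloride | C=CC[Mg]Cl | starting material
7 | (7R,8R)-7,8-dimethoxy-4-(prop-2-en-1-yl)-1-oxa-2-magnesaspiro[4.4]non-3-ene (alkenylmagnesium chelate) | C=CCC1=C[Mg]OC12C[C@@H](OC)[C@H](OC)C2 | intermediate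
8 | (3R,4R)-1-[(2Z)-hexa-2,5-dien-3-yl]-3,4-dimethoxycyclopentan-1-ol | C/C=C(/CC=C)C1(O)C[C@@H](OC)[C@H](OC)C1 | intermediate
9 | 4-methylphenol (p-cresol) | Cc1ccc(O)cc1 | starting material
10 | 2,6-dibromo-4-methylphenol | Cc1cc(Br)c(O)c(Br)c1 | intermediate
11 | 2,6-dibromo-4-(dibromomethyl)phenol | BrC(Br)c1cc(Br)c(O)c(Br)c1 | intermediate
12 | 3,5-dibromo-4-hydroxybenzaldehyde | O=Cc1cc(Br)c(O)c(Br)c1 | intermediate
13 | syringaldehyde (4-hydroxy-3,5-dimethoxybenzaldehyde) | O=Cc1cc(OC)c(O)c(OC)c1 | intermediate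
14 | 3,4,5-trimethoxybenzaldehyde | O=Cc1cc(OC)c(OC)c(OC)c1 | intermediate
15 | (2R,4R,5R)-2-[(1R,2S)-1-hydroxy-1-(3,4,5-trimethoxyphenyl)propan-2-yl]-4,5-dimethoxy-2-(prop-2-en-1-yl)cyclohexan-1-one | C=CC[C@]1([C@H](C)[C@@H](O)c2cc(OC)c(OC)c(OC)c2)C[C@@H](OC)[C@H](OC)CC1=O | intermediate
16 | megaphone, (4R,6R)-6-[(1R,2S)-1-hydroxy-1-(3,4,5-trimethoxyphenyl)propan-2-yl]-4-methoxy-6-(prop-2-en-1-yl)cyclohex-2-en-1-one | C=CC[C@]1([C@H](C)[C@@H](O)c2cc(OC)c(OC)c(OC)c2)C[C@@H](OC)C=CC1=O | target

**Step count and risks**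

Total steps: 7. Longest linear sequence: 5 steps (steps 1, 2, 3, 4 and 7; 1 → 2 → 3 → 5 → 8 → 16).

Step 7 (the proposed new step). Risks: acid-induced ionisation or proton-initiated rearrangement of the tertiary allylic alcohol, low reactivity of the electron-rich aldehyde, and incomplete catalyst control. The fallback uses known chemistry, sets out from 3 and 14 and comes back at 15. Ketone 3 is alkynylated with 1-propynylmagnesium bromide (LaCl3·2LiCl, THF) to (3R,4R)-3,4-dimethoxy-1-(prop-1-yn-1-yl)cyclopentan-1-ol F1. Anti-allylmagnesiation with 6 gives (7R,8R)-7,8-dimethoxy-3-methyl-4-(prop-2-en-1-yl)-1-oxa-2-magnesaspiro[4.4]non-3-ene F2, which is trapped with aldehyde 14 to give (3R,4R)-1-[(2Z)-1-hydroxy-2-methyl-1-(3,4,5-trimethoxyphenyl)hexa-2,5-dien-3-yl]-3,4-dimethoxycyclopentan-1-ol F3 as both carbinol epimers. MnO2 oxidises the benzylic allylic alcohol to (2Z)-3-[(3R,4R)-1-hydroxy-3,4-dimethoxycyclopentyl]-2-methyl-1-(3,4,5-trimethoxyphenyl)hexa-2,5-dien-1-one F4. An acid-promoted vinylogous α-ketol rearrangement (catalytic BF3·OEt2, CH2Cl2) shifts a ring CH2 to the enone β-carbon with ring expansion and gives (2R,4R,5R)-4,5-dimethoxy-2-[(2S)-1-oxo-1-(3,4,5-trimethoxyphenyl)propan-2-yl]-2-(prop-2-en-1-yl)cyclohexan-1-one F5. The quaternary carbon is formed here without catalyst control and C8 is equilibrated α to the aryl ketone, so F5 has to be separated by chromatography. Oxazaborolidine-catalysed borane reduction of the aryl ketone (the Me-CBS antipode that delivers the (7R) alcohol, reagent control at C7; selectivity over the hindered ring ketone is expected but not certain) gives 15, which goes through the DBU stage of step 7.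

Step 4. Risks: sluggish alkylation of the chelated alkenylmagnesium, and deprotonation of the terminal alkyne leading to over-alkylation. The fallback sets out from 5 and comes back at 8. Chelate 7 is formed as in step 4 but quenched with I2 to give (3R,4R)-1-[(1Z)-1-iodopenta-1,4-dien-2-yl]-3,4-dimethoxycyclopentan-1-ol F6. Negishi coupling with MeZnCl (Pd(PPh3)4, THF) then installs the methyl group with retention and gives 8.

Step 2. Risks: the addition is reversible, a small leak through the cis (meso) adduct erodes enantiopurity, and retro-Michael loss can occur on work-up. The fallback sets out from 2 and comes back at 3. Copper-catalysed conjugate borylation (B2pin2, CuCl, NaOtBu, Xantphos, MeOH, THF) anti to the methoxy group gives (3R,4R)-3-methoxy-4-(4,4,5,5-tetramethyl-1,3,2-dioxaborolan-2-yl)cyclopentan-1-one F7. Oxidation with NaBO3 (retention) gives (3R,4R)-3-hydroxy-4-methoxycyclopentan-1-one F8, and Ag2O/MeI methylation as in step 1 gives 3.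

**Further compounds**

F1 | step 7 | (3R,4R)-3,4-dimethoxy-1-(prop-1-yn-1-yl)cyclopentan-1-ol | CC#CC1(O)C[C@@H](OC)[C@H](OC)C1
F2 | step 7 | (7R,8R)-7,8-dimethoxy-3-methyl-4-(prop-2-en-1-yl)-1-oxa-2-magnesaspiro[4.4]non-3-ene | C=CCC1=C(C)[Mg]OC12C[C@@H](OC)[C@H](OC)C2
F3 | step 7 | (3R,4R)-1-[(2Z)-1-hydroxy-2-methyl-1-(3,4,5-trimethoxyphenyl)hexa-2,5-dien-3-yl]-3,4-dimethoxycyclopentan-1-ol | C=CC/C(=C(\C)C(O)c1cc(OC)c(OC)c(OC)c1)C1(O)C[C@@H](OC)[C@H](OC)C1
F4 | step 7 | (2Z)-3-[(3R,4R)-1-hydroxy-3,4-dimethoxycyclopentyl]-2-methyl-1-(3,4,5-trimethoxyphenyl)hexa-2,5-dien-1-one | C=CC/C(=C(\C)C(=O)c1cc(OC)c(OC)c(OC)c1)C1(O)C[C@@H](OC)[C@H](OC)C1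
F5 | step 7 | (2R,4R,5R)-4,5-dimethoxy-2-[(2S)-1-oxo-1-(3,4,5-trimethoxyphenyl)propan-2-yl]-2-(prop-2-en-1-yl)cyclohexan-1-one | C=CC[C@]1([C@H](C)C(=O)c2cc(OC)c(OC)c(OC)c2)C[C@@H](OC)[C@H](OC)CC1=O
F6 | step 4 | (3R,4R)-1-[(1Z)-1-iodopenta-1,4-dien-2-yl]-3,4-dimethoxycyclopentan-1-ol | C=CC/C(=C/I)C1(O)C[C@@H](OC)[C@H](OC)C1
F7 | step 2 | (3R,4R)-3-methoxy-4-(4,4,5,5-tetramethyl-1,3,2-dioxaborolan-2-yl)cyclopentan-1-one | O=C1C[C@@H](B2OC(C)(C)C(C)(C)O2)[C@H](OC)C1
F8 | step 2 | (3R,4R)-3-hydroxy-4-methoxycyclopentan-1-one | O=C1C[C@@H](O)[C@H](OC)C1
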